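## The problem

Target 24 is the bis(acetate) of a lyoniresinol-type 1-aryltetralin. A pentasubstituted ring A (C5–H, C6–OMe, C7–OH, C8–OMe) is fused to the saturated ring B (C1–C4). Ring C (4-hydroxy-3,5-dimethoxyphenyl) sits on C1, and C2 and C3 carry acetoxymethyl arms (C9' on C2, C9 on C3).

Ring B has to be closed beside the crowded diarylmethine C1, which lies between ring C and the peri methoxy group on C8. The three contiguous stereocentres (1S,2R,3R) are all-trans. None is α to a carbonyl group in 24, so none can be repaired by late epimerization.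

C1 and C2 are neighbours in an open chain before ring B exists and can be set there by one external controller. C3 must then be set by C2 (supported by C1) in the ring-forming event.

The two primary acetates rule out late base, hydride or organometallic steps. The two 2,6-dimethoxyphenols are easily oxidized, ring C especially, since it is para to the benzhydrylic C1–H. They must therefore stay masked until a final neutral unmasking, and the 1,2,3-trioxygenated arenes limit the use of strong Lewis acids.

The enabling feature is that C3 is bonded both to the benzylic methylene C4 of ring A and to the oxygen-bearing C9. A radical at C4 can add to C3 of a C3=C9 alkenylboronate, and the boron left on C9 is a masked hydroxyl.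

## Retrosynthesis

**End game, 24 back to 20.** The two aryl O–benzyl bonds, the two acetyl C–O bonds, the Si–O bond at C9' and the C9–O bond are cut in turn (24 ⇐ 23 ⇐ 22 ⇐ 21 ⇐ 20). Hydrogenolysis is placed last because it is the only unmasking that leaves primary acetates and free syringyl phenols untouched. The C9 oxygen is traced back to a C–B bond because a boronate survives radical conditions, whereas a free or acylated oxygen on an alkene would not activate it for radical addition. Boronate 20 is barely simpler than 24 in skeleton, but every oxygen is differentiated. The forward steps must be mild and chemoselective, nothing more.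

**Key disconnection, 20 to 19.** The C3–C4 bond is cut to give benzylic bromide 19, which carries an (E)-alkenylboronate. Cutting C1–C8a or C1–C2 instead would leave C3 to be made by an intermolecular, less controllable event. Cutting C3–C4 closes ring B, creates C3 and installs the C9 oxygen handle in one operation. The price is that C3 is formed under kinetic control with no later correction. To strengthen this from within, the C2 arm carries the bulky tert-butyldiphenylsilyl group, the radical precursor is made only at the last moment, and the stannane is to be kept dilute. Bromide 19 is acyclic, with only C1 and C2 as stereocentres.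

**Radical precursor, 19 back to 17.** The C4–Br bond is traced to the benzylic silyl ether of 18. The C3=C9 double bond is traced to aldehyde 17 and a one-carbon boron-bearing chromium carbenoid. A non-basic olefination is required because C2 of 17 is an epimerizable α-stereocentre with a β-silyloxy group. The benzylic oxygen must be orthogonal to the C9' silyl ether, hence the tert-butyldimethylsilyl/tert-butyldiphenylsilyl pair.

**C2–C9' bond, 17 back to 12.** Aldehyde 17 comes from imide 15 through alcohol 16. The C2–C9' bond of 14 is cut to the 3,3-diarylpropanoyl imide 12 and a one-carbon electrophile. Using the imide enolate lets the oxazolidinone, rather than the adjacent C1, dictate C2. C9' must be silylated before the auxiliary is reduced off, because C2 is stereogenic only while its two one-carbon arms differ.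

**C1–ring C bond, 12 back to 8 and 11.** The bond from C1 to ring C is cut to cinnamoyl imide 8 and aryl Grignard reagent 11. The unhindered ring C aryl is chosen as the nucleophile and the doubly ortho-substituted ring A cinnamoyl as the acceptor, because a 2,6-disubstituted arylcopper would transfer poorly. The same auxiliary then serves C1 and C2.

**Fragments, 8 back to 1, 6 and 9.** The C8a–C1 bond of 8 is cut by a Heck disconnection to aryl bromide 5 and acryloyl imide 7. Bromide 5 derives from syringaldehyde 1 through 2, 3 and 4: the formyl carbon of 1 becomes C4, and the bromine enters ortho to it at the future C8a. Imide 7 comes from auxiliary 6, and 11 from phenol 9 through 10. All three starting materials are commercial.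

## Roads not taken

**Alternative 1:** The cut is C2–C3 together with C1–C8a, so that both halves come from one monomer, the N-sinapoyl oxazolidinone A1, whose auxiliary is of the appropriate hand to give A2. A laccase with dioxygen would oxidize two molecules of A1 to phenoxyl radicals that couple at their β-carbons, and the bis(quinone methide) would close C1–C8a to give dihydronaphthalene A2.
- Merits: the whole carbon skeleton with all its oxygens arises in one step from a monomer that needs no phenol protection. C3 of A2 ends up next to a carbonyl group, so the 2,3-relationship can be equilibrated after reduction of the C3=C4 double bond. In step count and atom economy this road is clearly better than the chosen one.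
- Weak points: absolute and relative control in a free phenoxyl-radical coupling is uncertain. A hydrophobic imide is an untested laccase substrate. A2 still needs a stereoselective alkene reduction and reduction of two imides in the presence of free phenols. Aliphatic hydroxyls must then be acetylated selectively beside two phenols, which brings protection steps back.
- Comparison: the chosen plan (12, 14) sets C1 and C2 through closed chelate models and keeps the phenols masked throughout, so each stereocentre is predictable. It pays for this with length.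

**Alternative 2:** The cut is C2–C9' together with C3–C9. Dichloroketene A4, generated in the flask by zinc dechlorination of its acid chloride precursor, would add across C2=C3 of the 1-aryl-1,4-dihydronaphthalene A3, anti to ring C, to give the cis-fused dichlorocyclobutanone A5.
- Merits: both one-carbon arms arrive in one step, the C1 stereocentre steers the face, and either regiochemistry serves.
- Weak points: a suprafacial cycloaddition necessarily gives the 2,3-cis relationship. C3 would have to be inverted after dechlorination and ring cleavage, and on an open-chain carbonyl derivative, because cis-fused lactones of this family are the more stable ones. A3 is a skipped diene with a doubly benzylic, allylic C1–H that isomerizes or aromatizes easily, notably with the zinc salts formed, and it needs an enantioselective synthesis of its own.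
- Comparison: this road can correct C3, which the chosen plan cannot. Against that, the chosen plan forms 2,3-trans directly in 20 and never passes through a skipped diene or the wrong C3 configuration.

**Alternative 3:** The cut is C1–C2 together with C3–C4. UV irradiation of the 2-benzylbenzaldehyde A6 would give its hydroxy-ortho-quinodimethane, which would add dimethyl fumarate A7 on a chiral titanium Lewis acid to give tetralin diester A8.
- Merits: ring B, two C–C bonds and three stereocentres form in one convergent step from an achiral precursor. The 2,3-trans relationship is guaranteed by the fumarate geometry. On the most delicate point of the chosen plan, the C3 configuration, this road is intrinsically safer, and it is also considerably shorter.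
- Weak points: the (E,E)-dienol must hold the ring C aryl in the plane beside the C8 methoxy group. This strained geometry puts the 1,2-relationship and the enantioselectivity of an untested substrate class in doubt. The C4 hydroxyl of A8 must be removed, and both esters reduced, before acetylation.
- Comparison: the chosen plan sets against this the stoichiometric but well-understood auxiliary control of C1 and C2, the absence of a deoxygenation, and a thermal, scalable ring closure.

Key step: step 15

Remark on numbering: the labels C1–C8a, C9 (on C3) and C9' (on C2) of the target tetralin are used for the corresponding atoms of every intermediate.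

Assumption: the arylcopper is taken to attack the magnesium-chelated syn-s-cis enoyl imide, and the one-carbon electrophile the chelated titanium Z-enolate, each anti to the C4 benzyl group of the auxiliary; on this basis the (R)-configured auxiliary 6 is required for (1S,2R,3R)-24.

## Route

Step 1
Reactants: 1 syringaldehyde (4-hydroxy-3,5-dimethoxybenzaldehyde)
Product: 2 4-(benzyloxy)-3,5-dimethoxybenzaldehyde
Conditions: BnBr, K2CO3, DMF, 60 °C
Reagents that add atoms: benzyl bromide, BrCc1ccccc1
Why: Williamson etherification of an acidic, hindered phenol; the benzyl ether masks the ring A phenol until the final hydrogenolysis.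

Step 2
Reactants: 2 4-(benzyloxy)-3,5-dimethoxybenzaldehyde
Product: 3 4-(benzyloxy)-2-bromo-3,5-dimethoxybenzaldehyde
Conditions: NBS, CHCl3, reflux, dark
Reagents that add atoms: N-bromosuccinimide, O=C1CCC(=O)N1Br
Why: Electrophilic aromatic bromination; the two free positions are equivalent and each is ortho to one methoxy group and para to the other, as in the known monobromination of 3,4,5-trialkoxybenzaldehydes.

Step 3
Reactants: 3 4-(benzyloxy)-2-bromo-3,5-dimethoxybenzaldehyde
Product: 4 [4-(benzyloxy)-2-bromo-3,5-dimethoxyphenyl]methanol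
Conditions: NaBH4, MeOH/THF, 0 °C
Reagents that add atoms: none
Why: Borohydride reduction of an aryl aldehyde; the aryl bromide and ethers are inert, and the formyl carbon becomes the future C4.

Step 4
Reactants: 4 [4-(benzyloxy)-2-bromo-3,5-dimethoxyphenyl]methanol
Product: 5 {[4-(benzyloxy)-2-bromo-3,5-dimethoxyphenyl]methoxy}(tert-butyl)dimethylsilane
Conditions: TBSCl, imidazole, DMF, rt
Reagents that add atoms: tert-butyldimethylsilyl chloride, CC(C)(C)[Si](C)(C)Cl
Why: Standard silylation of a primary benzylic alcohol; the silyl ether tolerates organomagnesium, enolate and hydride steps and is later the direct precursor of the benzylic bromide.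

Step 5
Reactants: 6 (R)-4-benzyloxazolidin-2-one
Product: 7 (R)-3-acryloyl-4-benzyloxazolidin-2-one
Conditions: acryloyl chloride, Et3N, LiCl, THF, 0 °C to rt
Reagents that add atoms: acryloyl chloride, C=CC(Cl)=O
Why: Lithium chloride/amine-promoted N-acylation of an oxazolidinone, which avoids a strongly basic lithiated carbamate that would polymerize the acrylate; the three acryloyl carbons become C1, C2 and C3.

Step 6
Reactants: 5 {[4-(benzyloxy)-2-bromo-3,5-dimethoxyphenyl]methoxy}(tert-butyl)dimethylsilane; 7 (R)-3-acryloyl-4-benzyloxazolidin-2-one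
Product: 8 (R)-4-benzyl-3-[(E)-3-{3-(benzyloxy)-6-[(tert-butyldimethylsilyloxy)methyl]-2,4-dimethoxyphenyl}prop-2-enoyl]oxazolidin-2-one
Conditions: Pd2(dba)3 (cat.), [HP(t-Bu)3]BF4 (cat.), Cy2NMe, dioxane, 80 °C
Reagents that add atoms: none
Why: Heck reaction; the bulky electron-rich trialkylphosphine lets zerovalent palladium insert into an electron-rich, doubly ortho-substituted aryl bromide, and syn insertion followed by syn β-hydride elimination gives the E-enoyl imide and forms the C8a–C1 bond.

Step 7
Reactants: 9 4-bromo-2,6-dimethoxyphenol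
Product: 10 2-(benzyloxy)-5-bromo-1,3-dimethoxybenzene
Conditions: BnBr, K2CO3, DMF, 60 °C
Reagents that add atoms: benzyl bromide, BrCc1ccccc1
Why: Williamson etherification; masks the ring C phenol in the same way as ring A so that both are released together at the end.

Step 8
Reactants: 10 2-(benzyloxy)-5-bromo-1,3-dimethoxybenzene; 8 (R)-4-benzyl-3-[(E)-3-{3-(benzyloxy)-6-[(tert-butyldimethylsilyloxy)methyl]-2,4-dimethoxyphenyl}prop-2-enoyl]oxazolidin-2-one
Product: 12 (R)-4-benzyl-3-[(3S)-3-[4-(benzyloxy)-3,5-dimethoxyphenyl]-3-{3-(benzyloxy)-6-[(tert-butyldimethylsilyloxy)methyl]-2,4-dimethoxyphenyl}propanoyl]oxazolidin-2-one, via aryl Grignard reagent 11 (not isolated)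
Conditions: Mg, THF, reflux (gives 11); CuBr·SMe2 (0.5 equiv), THF/Me2S, −40 °C; then 8, −40 to −10 °C; aq NH4Cl
Reagents that add atoms: none
Why: Copper-mediated conjugate addition of an aryl Grignard reagent to an N-enoyl oxazolidinone; the arylcopper attacks the β-carbon of the magnesium-chelated syn-s-cis imide on the face opposite the benzyl group, which sets C1 as S. Enoyl oxazolidinones with 2,6-disubstituted β-aryl groups are known to accept such reagents.

Step 9
Reactants: 12 (R)-4-benzyl-3-[(3S)-3-[4-(benzyloxy)-3,5-dimethoxyphenyl]-3-{3-(benzyloxy)-6-[(tert-butyldimethylsilyloxy)methyl]-2,4-dimethoxyphenyl}propanoyl]oxazolidin-2-one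
Product: 14 (R)-4-benzyl-3-[(2S,3S)-3-[4-(benzyloxy)-3,5-dimethoxyphenyl]-3-{3-(benzyloxy)-6-[(tert-butyldimethylsilyloxy)methyl]-2,4-dimethoxyphenyl}-2-(hydroxymethyl)propanoyl]oxazolidin-2-one, via trichlorotitanium Z-enolate 13 (not isolated)
Conditions: TiCl4, i-Pr2NEt, CH2Cl2, 0 °C; then 1,3,5-trioxane, TiCl4, 0 °C; aq NH4Cl
Reagents that add atoms: 1,3,5-trioxane, C1OCOCO1
Why: Evans hydroxymethylation of a chelated titanium Z-enolate (alkylation-type stereocontrol); the formaldehyde equivalent attacks the enolate face opposite the benzyl group, which sets C2 (2S here, the configuration that becomes 2R in 24) and places C9' trans to ring C in the later ring.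

Step 10
Reactants: 14 (R)-4-benzyl-3-[(2S,3S)-3-[4-(benzyloxy)-3,5-dimethoxyphenyl]-3-{3-(benzyloxy)-6-[(tert-butyldimethylsilyloxy)methyl]-2,4-dimethoxyphenyl}-2-(hydroxymethyl)propanoyl]oxazolidin-2-one
Product: 15 (R)-4-benzyl-3-[(2S,3S)-3-[4-(benzyloxy)-3,5-dimethoxyphenyl]-3-{3-(benzyloxy)-6-[(tert-butyldimethylsilyloxy)methyl]-2,4-dimethoxyphenyl}-2-{[(tert-butyldiphenylsilyl)oxy]methyl}propanoyl]oxazolidin-2-one
Conditions: TBDPSCl, imidazole, DMF, rt
Reagents that add atoms: tert-butyldiphenylsilyl chloride, CC(C)(C)[Si](Cl)(c1ccccc1)c1ccccc1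
Why: Silylation of a primary alcohol under non-basic conditions that avoid retro-aldol loss of the new carbon; the bulky, robust group keeps C9' distinct from C3 (so C2 stays stereogenic) and is orthogonal to the benzylic silyl ether.

Step 11
Reactants: 15 (R)-4-benzyl-3-[(2S,3S)-3-[4-(benzyloxy)-3,5-dimethoxyphenyl]-3-{3-(benzyloxy)-6-[(tert-butyldimethylsilyloxy)methyl]-2,4-dimethoxyphenyl}-2-{[(tert-butyldiphenylsilyl)oxy]methyl}propanoyl]oxazolidin-2-one
Product: 16 (2R,3S)-3-[4-(benzyloxy)-3,5-dimethoxyphenyl]-3-{3-(benzyloxy)-6-[(tert-butyldimethylsilyloxy)methyl]-2,4-dimethoxyphenyl}-2-{[(tert-butyldiphenylsilyl)oxy]methyl}propan-1-ol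
Conditions: LiBH4, MeOH (1 equiv), THF, 0 °C
Reagents that add atoms: none
Why: Reductive cleavage of the exocyclic imide carbonyl by lithium borohydride, the standard removal of an oxazolidinone auxiliary; auxiliary 6 is recovered, and the stereocentres are not touched because no enolizable carbonyl remains.

Step 12
Reactants: 16 (2R,3S)-3-[4-(benzyloxy)-3,5-dimethoxyphenyl]-3-{3-(benzyloxy)-6-[(tert-butyldimethylsilyloxy)methyl]-2,4-dimethoxyphenyl}-2-{[(tert-butyldiphenylsilyl)oxy]methyl}propan-1-ol
Product: 17 (2S,3S)-3-[4-(benzyloxy)-3,5-dimethoxyphenyl]-3-{3-(benzyloxy)-6-[(tert-butyldimethylsilyloxy)methyl]-2,4-dimethoxyphenyl}-2-{[(tert-butyldiphenylsilyl)oxy]methyl}propanal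
Conditions: Dess–Martin periodinane, NaHCO3, CH2Cl2, 0 °C to rt
Reagents that add atoms: none
Why: Dess–Martin oxidation under buffered, non-basic conditions, which should leave the α-stereocentre C2 and the β-silyloxy group intact; the aldehyde is used at once.

Step 13
Reactants: 17 (2S,3S)-3-[4-(benzyloxy)-3,5-dimethoxyphenyl]-3-{3-(benzyloxy)-6-[(tert-butyldimethylsilyloxy)methyl]-2,4-dimethoxyphenyl}-2-{[(tert-butyldiphenylsilyl)oxy]methyl}propanal
Product: 18 2-[(1E,3S,4S)-4-[4-(benzyloxy)-3,5-dimethoxyphenyl]-4-{3-(benzyloxy)-6-[(tert-butyldimethylsilyloxy)methyl]-2,4-dimethoxyphenyl}-3-{[(tert-butyldiphenylsilyl)oxy]methyl}but-1-en-1-yl]-4,4,5,5-tetramethyl-1,3,2-dioxaborolane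
Conditions: Cl2CHB(pin), CrCl2, LiI, THF, rt
Reagents that add atoms: 2-(dichloromethyl)-4,4,5,5-tetramethyl-1,3,2-dioxaborolane, ClC(Cl)B1OC(C)(C)C(C)(C)O1
Why: Takai–Utimoto boryl-olefination; the geminal dichromium carbenoid formed by divalent chromium adds to the aldehyde and eliminates to the E-alkenylboronate, and the non-basic medium should spare the epimerizable C2; this step installs C9 with its boron.

Step 14
Reactants: 18 2-[(1E,3S,4S)-4-[4-(benzyloxy)-3,5-dimethoxyphenyl]-4-{3-(benzyloxy)-6-[(tert-butyldimethylsilyloxy)methyl]-2,4-dimethoxyphenyl}-3-{[(tert-butyldiphenylsilyl)oxy]methyl}but-1-en-1-yl]-4,4,5,5-tetramethyl-1,3,2-dioxaborolane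
Product: 19 2-[(1E,3S,4S)-4-[3-(benzyloxy)-6-(bromomethyl)-2,4-dimethoxyphenyl]-4-[4-(benzyloxy)-3,5-dimethoxyphenyl]-3-{[(tert-butyldiphenylsilyl)oxy]methyl}but-1-en-1-yl]-4,4,5,5-tetramethyl-1,3,2-dioxaborolane
Conditions: Ph3PBr2, CH2Cl2, 0 °C to rt
Reagents that add atoms: dibromotriphenylphosphorane, BrP(Br)(c1ccccc1)(c1ccccc1)c1ccccc1
Why: Direct conversion of a silyl ether into a bromide by dibromotriphenylphosphorane (silyl transfer to bromide, then displacement of triphenylphosphine oxide from the oxyphosphonium ion); the electron-rich benzylic tert-butyldimethylsilyl ether should react far faster than the hindered primary tert-butyldiphenylsilyl ether, and the alkenylboronate and aryl ethers are inert.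

Step 15
Reactants: 19 2-[(1E,3S,4S)-4-[3-(benzyloxy)-6-(bromomethyl)-2,4-dimethoxyphenyl]-4-[4-(benzyloxy)-3,5-dimethoxyphenyl]-3-{[(tert-butyldiphenylsilyl)oxy]methyl}but-1-en-1-yl]-4,4,5,5-tetramethyl-1,3,2-dioxaborolane
Product: 20 tert-butyl{[(1S,2S,3R)-7-(benzyloxy)-1-[4-(benzyloxy)-3,5-dimethoxyphenyl]-6,8-dimethoxy-3-[(4,4,5,5-tetramethyl-1,3,2-dioxaborolan-2-yl)methyl]-1,2,3,4-tetrahydronaphthalen-2-yl]methoxy}diphenylsilane
Conditions: Bu3SnH (1.3 equiv), AIBN (0.2 equiv), syringe pump over 8 h, PhH (0.005 M), reflux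
Reagents that add atoms: none
Why: Tributylstannyl radicals abstract bromine from 19 to give the ring A benzylic radical at C4, which adds to C3 of the E-alkenylboronate; the resulting C9 radical, stabilized by the vacant boron orbital, takes hydrogen from the stannane and carries the chain. The closest known reaction types are tin hydride cyclizations onto alkenylboronic esters through α-boryl radicals and 6-exo closures of ortho-tethered benzylic radicals. Ring B closes in the 6-exo-trig mode; 7-endo attack at C9 would leave an unstabilized secondary radical and is disfavoured by the exo preference and by the boron substituent. The new stereocentre C3 is controlled by C2: in the chair-like transition state the large silyloxymethyl arm on C2 lies pseudo-equatorial and anti to the forming C3–C4 bond, with the ring C aryl on C1 trans to it, so the boryl-methyl arm should emerge trans to C9'; C9 itself is not stereogenic. The step needs ring closure to outrun hydrogen transfer to the stabilized benzylic radical, which slow stannane addition at high dilution and the matched polarity of an electron-rich radical with an electron-poor alkenylboronate should secure. It also needs 2,3-trans selectivity, for which the fixed C1 and C2 configurations and the bulk of the tert-butyldiphenylsilyl group are the only control elements, since C3 cannot be corrected afterwards.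

Step 16
Reactants: 20 tert-butyl{[(1S,2S,3R)-7-(benzyloxy)-1-[4-(benzyloxy)-3,5-dimethoxyphenyl]-6,8-dimethoxy-3-[(4,4,5,5-tetramethyl-1,3,2-dioxaborolan-2-yl)methyl]-1,2,3,4-tetrahydronaphthalen-2-yl]methoxy}diphenylsilane
Product: 21 [(1S,2R,3R)-7-(benzyloxy)-1-[4-(benzyloxy)-3,5-dimethoxyphenyl]-2-{[(tert-butyldiphenylsilyl)oxy]methyl}-6,8-dimethoxy-1,2,3,4-tetrahydronaphthalen-3-yl]methanol
Conditions: NaBO3·4H2O, THF/H2O, rt
Reagents that add atoms: sodium perborate, [Na+].[Na+].O[B-]1(O)OO[B-](O)(O)OO1
Why: Oxidation of a primary alkylboronic ester by perborate (1,2-migration of carbon from boron to oxygen); the mild, weakly basic medium leaves silyl and benzyl ethers alone and reveals the C9 hydroxyl.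

Step 17
Reactants: 21 [(1S,2R,3R)-7-(benzyloxy)-1-[4-(benzyloxy)-3,5-dimethoxyphenyl]-2-{[(tert-butyldiphenylsilyl)oxy]methyl}-6,8-dimethoxy-1,2,3,4-tetrahydronaphthalen-3-yl]methanol
Product: 22 [(1S,2R,3R)-7-(benzyloxy)-1-[4-(benzyloxy)-3,5-dimethoxyphenyl]-6,8-dimethoxy-1,2,3,4-tetrahydronaphthalene-2,3-diyl]dimethanol
Conditions: TBAF, AcOH, THF, rt
Reagents that add atoms: none
Why: Fluoride-induced cleavage of the primary silyl ether, buffered with acetic acid; benzyl ethers are unaffected.

Step 18
Reactants: 22 [(1S,2R,3R)-7-(benzyloxy)-1-[4-(benzyloxy)-3,5-dimethoxyphenyl]-6,8-dimethoxy-1,2,3,4-tetrahydronaphthalene-2,3-diyl]dimethanol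
Product: 23 [(1S,2R,3R)-7-(benzyloxy)-1-[4-(benzyloxy)-3,5-dimethoxyphenyl]-6,8-dimethoxy-1,2,3,4-tetrahydronaphthalene-2,3-diyl]bis(methylene) diacetate
Conditions: Ac2O, pyridine, DMAP (cat.), CH2Cl2, rt
Reagents that add atoms: acetic anhydride, CC(=O)OC(C)=O
Why: Nucleophile-catalysed acetylation of two primary alcohols; the phenols are still benzylated, so no chemoselectivity problem arises.

Step 19
Reactants: 23 [(1S,2R,3R)-7-(benzyloxy)-1-[4-(benzyloxy)-3,5-dimethoxyphenyl]-6,8-dimethoxy-1,2,3,4-tetrahydronaphthalene-2,3-diyl]bis(methylene) diacetate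
Product: 24 [(1S,2R,3R)-7-hydroxy-1-(4-hydroxy-3,5-dimethoxyphenyl)-6,8-dimethoxy-1,2,3,4-tetrahydronaphthalene-2,3-diyl]bis(methylene) diacetate
Conditions: H2 (1 atm), Pd/C, EtOAc/MeOH, rt
Reagents that add atoms: none
Why: Hydrogenolysis of two aryl benzyl ethers under neutral conditions; the primary acetates, the tetralin C–C bonds and the three stereocentres should be unaffected.

## Compound list

1 | syringaldehyde (4-hydroxy-3,5-dimethoxybenzaldehyde) | COc1cc(C=O)cc(OC)c1O | starting material
2 | 4-(benzyloxy)-3,5-dimethoxybenzaldehyde | COc1cc(C=O)cc(OC)c1OCc1ccccc1 | intermediate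
3 | 4-(benzyloxy)-2-bromo-3,5-dimethoxybenzaldehyde | COc1cc(C=O)c(Br)c(OC)c1OCc1ccccc1 | intermediate
4 | [4-(benzyloxy)-2-bromo-3,5-dimethoxyphenyl]methanol | COc1cc(CO)c(Br)c(OC)c1OCc1ccccc1 | intermediate
5 | {[4-(benzyloxy)-2-bromo-3,5-dimethoxyphenyl]methoxy}(tert-butyl)dimethylsilane | COc1cc(CO[Si](C)(C)C(C)(C)C)c(Br)c(OC)c1OCc1ccccc1 | intermediate
6 | (R)-4-benzyloxazolidin-2-one | O=C1OC[C@@H](Cc2ccccc2)N1 | starting material
7 | (R)-3-acryloyl-4-benzyloxazolidin-2-one | C=CC(=O)N1[C@H](Cc2ccccc2)COC1=O | intermediate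
8 | (R)-4-benzyl-3-[(E)-3-{3-(benzyloxy)-6-[(tert-butyldimethylsilyloxy)methyl]-2,4-dimethoxyphenyl}prop-2-enoyl]oxazolidin-2-one | COc1cc(CO[Si](C)(C)C(C)(C)C)c(/C=C/C(=O)N2[C@H](Cc3ccccc3)COC2=O)c(OC)c1OCc1ccccc1 | intermediate
9 | 4-bromo-2,6-dimethoxyphenol | COc1cc(Br)cc(OC)c1O | starting material
10 | 2-(benzyloxy)-5-bromo-1,3-dimethoxybenzene | COc1cc(Br)cc(OC)c1OCc1ccccc1 | intermediate
11 | [4-(benzyloxy)-3,5-dimethoxyphenyl]magnesium bromide | COc1cc([Mg]Br)cc(OC)c1OCc1ccccc1 | intermediate (not isolated)
12 | (R)-4-benzyl-3-[(3S)-3-[4-(benzyloxy)-3,5-dimethoxyphenyl]-3-{3-(benzyloxy)-6-[(tert-butyldimethylsilyloxy)methyl]-2,4-dimethoxyphenyl}propanoyl]oxazolidin-2-one | COc1cc([C@@H](c2c(CO[Si](C)(C)C(C)(C)C)cc(OC)c(OCc3ccccc3)c2OC)CC(=O)N2[C@H](Cc3ccccc3)COC2=O)cc(OC)c1OCc1ccccc1 | intermediate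
13 | trichlorotitanium (Z)-enolate of imide 12 | COc1cc([C@@H](c2c(CO[Si](C)(C)C(C)(C)C)cc(OC)c(OCc3ccccc3)c2OC)/C=C(\O[Ti](Cl)(Cl)Cl)N2[C@H](Cc3ccccc3)COC2=O)cc(OC)c1OCc1ccccc1 | intermediate (not isolated)
14 | (R)-4-benzyl-3-[(2S,3S)-3-[4-(benzyloxy)-3,5-dimethoxyphenyl]-3-{3-(benzyloxy)-6-[(tert-butyldimethylsilyloxy)methyl]-2,4-dimethoxyphenyl}-2-(hydroxymethyl)propanoyl]oxazolidin-2-one | COc1cc([C@@H](c2c(CO[Si](C)(C)C(C)(C)C)cc(OC)c(OCc3ccccc3)c2OC)[C@@H](CO)C(=O)N2[C@H](Cc3ccccc3)COC2=O)cc(OC)c1OCc1ccccc1 | intermediate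
15 | (R)-4-benzyl-3-[(2S,3S)-3-[4-(benzyloxy)-3,5-dimethoxyphenyl]-3-{3-(benzyloxy)-6-[(tert-butyldimethylsilyloxy)methyl]-2,4-dimethoxyphenyl}-2-{[(tert-butyldiphenylsilyl)oxy]methyl}propanoyl]oxazolidin-2-one | COc1cc([C@@H](c2c(CO[Si](C)(C)C(C)(C)C)cc(OC)c(OCc3ccccc3)c2OC)[C@@H](CO[Si](c2ccccc2)(c2ccccc2)C(C)(C)C)C(=O)N2[C@H](Cc3ccccc3)COC2=O)cc(OC)c1OCc1ccccc1 | intermediate
16 | (2R,3S)-3-[4-(benzyloxy)-3,5-dimethoxyphenyl]-3-{3-(benzyloxy)-6-[(tert-butyldimethylsilyloxy)methyl]-2,4-dimethoxyphenyl}-2-{[(tert-butyldiphenylsilyl)oxy]methyl}propan-1-ol | COc1cc([C@@H](c2c(CO[Si](C)(C)C(C)(C)C)cc(OC)c(OCc3ccccc3)c2OC)[C@@H](CO[Si](c2ccccc2)(c2ccccc2)C(C)(C)C)CO)cc(OC)c1OCc1ccccc1 | intermediate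
17 | (2S,3S)-3-[4-(benzyloxy)-3,5-dimethoxyphenyl]-3-{3-(benzyloxy)-6-[(tert-butyldimethylsilyloxy)methyl]-2,4-dimethoxyphenyl}-2-{[(tert-butyldiphenylsilyl)oxy]methyl}propanal | COc1cc([C@@H](c2c(CO[Si](C)(C)C(C)(C)C)cc(OC)c(OCc3ccccc3)c2OC)[C@@H](CO[Si](c2ccccc2)(c2ccccc2)C(C)(C)C)C=O)cc(OC)c1OCc1ccccc1 | intermediate
18 | 2-[(1E,3S,4S)-4-[4-(benzyloxy)-3,5-dimethoxyphenyl]-4-{3-(benzyloxy)-6-[(tert-butyldimethylsilyloxy)methyl]-2,4-dimethoxyphenyl}-3-{[(tert-butyldiphenylsilyl)oxy]methyl}but-1-en-1-yl]-4,4,5,5-tetramethyl-1,3,2-dioxaborolane | COc1cc([C@@H](c2c(CO[Si](C)(C)C(C)(C)C)cc(OC)c(OCc3ccccc3)c2OC)[C@@H](CO[Si](c2ccccc2)(c2ccccc2)C(C)(C)C)/C=C/B2OC(C)(C)C(C)(C)O2)cc(OC)c1OCc1ccccc1 | intermediate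
19 | 2-[(1E,3S,4S)-4-[3-(benzyloxy)-6-(bromomethyl)-2,4-dimethoxyphenyl]-4-[4-(benzyloxy)-3,5-dimethoxyphenyl]-3-{[(tert-butyldiphenylsilyl)oxy]methyl}but-1-en-1-yl]-4,4,5,5-tetramethyl-1,3,2-dioxaborolane | COc1cc([C@@H](c2c(CBr)cc(OC)c(OCc3ccccc3)c2OC)[C@@H](CO[Si](c2ccccc2)(c2ccccc2)C(C)(C)C)/C=C/B2OC(C)(C)C(C)(C)O2)cc(OC)c1OCc1ccccc1 | intermediate
20 | tert-butyl{[(1S,2S,3R)-7-(benzyloxy)-1-[4-(benzyloxy)-3,5-dimethoxyphenyl]-6,8-dimethoxy-3-[(4,4,5,5-tetramethyl-1,3,2-dioxaborolan-2-yl)methyl]-1,2,3,4-tetrahydronaphthalen-2-yl]methoxy}diphenylsilane | COc1cc([C@H]2c3c(cc(OC)c(OCc4ccccc4)c3OC)C[C@@H](CB4OC(C)(C)C(C)(C)O4)[C@@H]2CO[Si](c2ccccc2)(c2ccccc2)C(C)(C)C)cc(OC)c1OCc1ccccc1 | intermediate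
21 | [(1S,2R,3R)-7-(benzyloxy)-1-[4-(benzyloxy)-3,5-dimethoxyphenyl]-2-{[(tert-butyldiphenylsilyl)oxy]methyl}-6,8-dimethoxy-1,2,3,4-tetrahydronaphthalen-3-yl]methanol | COc1cc([C@H]2c3c(cc(OC)c(OCc4ccccc4)c3OC)C[C@@H](CO)[C@@H]2CO[Si](c2ccccc2)(c2ccccc2)C(C)(C)C)cc(OC)c1OCc1ccccc1 | intermediate
22 | [(1S,2R,3R)-7-(benzyloxy)-1-[4-(benzyloxy)-3,5-dimethoxyphenyl]-6,8-dimethoxy-1,2,3,4-tetrahydronaphthalene-2,3-diyl]dimethanol | COc1cc([C@H]2c3c(cc(OC)c(OCc4ccccc4)c3OC)C[C@@H](CO)[C@@H]2CO)cc(OC)c1OCc1ccccc1 | intermediate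
23 | [(1S,2R,3R)-7-(benzyloxy)-1-[4-(benzyloxy)-3,5-dimethoxyphenyl]-6,8-dimethoxy-1,2,3,4-tetrahydronaphthalene-2,3-diyl]bis(methylene) diacetate | COc1cc([C@H]2c3c(cc(OC)c(OCc4ccccc4)c3OC)C[C@@H](COC(C)=O)[C@@H]2COC(C)=O)cc(OC)c1OCc1ccccc1 | intermediate
24 | [(1S,2R,3R)-7-hydroxy-1-(4-hydroxy-3,5-dimethoxyphenyl)-6,8-dimethoxy-1,2,3,4-tetrahydronaphthalene-2,3-diyl]bis(methylene) diacetate | COc1cc([C@H]2c3c(cc(OC)c(O)c3OC)C[C@@H](COC(C)=O)[C@@H]2COC(C)=O)cc(OC)c1O | target

## Step count and least certain steps

Total: 19 steps. Longest linear sequence: 17 steps, from 1 through steps 1–4, 6 and 8–19.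

**Step 15 (key step).** Two processes threaten it. Hydrogen transfer from the stannane to the stabilized benzylic radical may outrun ring closure, giving simple reduction. More seriously, facial discrimination at C3 may be poor, because the E-alkene carries only hydrogen cis to C2 and so the conformation about C2–C3 is held only by the chair preference. Premature reduction can be met within the step by slower addition or a slower hydrogen donor, but an epimer at C3 cannot be repaired.

The fallback therefore changes the substrate geometry to bring allylic 1,3-strain into play: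
- From aldehyde 17, Stork–Zhao olefination (iodomethyltriphenylphosphonium iodide, NaHMDS, THF/DMPU, −78 °C) would give the (Z)-vinyl iodide F1.
- Miyaura borylation with retention (B2pin2, PdCl2(PPh3)2, PPh3, KOPh, toluene, 50 °C) would give the (Z)-alkenylboronate F2, the geometric isomer of 18.
- Ph3PBr2 as in step 14 would give the (Z)-configured benzylic bromide F3.
- Cyclization of F3 under the conditions of step 15 returns to the route at 20, since the alkene geometry is lost in the product.

In F3 the boron substituent cis to C2 forces the C2–H bond into the alkene plane. C9' then lies anti to the incoming C4 radical, which should enforce the 2,3-trans outcome.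

**Step 8.** The β-carbon of 8 is shielded by two ortho substituents, so the conjugate addition may be sluggish. Warming then invites attack at the imide carbonyls and erosion of facial selectivity. The fallback moves stereocontrol from the auxiliary to a catalyst that can be heated:
- From bromide 5, a Heck reaction with methyl acrylate (catalyst of step 6) would give the methyl cinnamate F4.
- Grignard reagent 11 with B(OMe)3 and acidic work-up would give the arylboronic acid F5.
- A Hayashi–Miyaura addition of F5 to F4 ([RhCl(C2H4)2]2 with a chiral bicyclic diene ligand of the antipode that gives 3S, KOH, dioxane/H2O, 60 °C) would give the methyl (3S)-3,3-diarylpropanoate F6.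
- LiOH would give the acid F7.
- Pivaloyl chloride/Et3N would give the mixed anhydride F8, which acylates 6 (LiCl) to rejoin the route at 12.

**Step 9.** Free TiCl4 may ionize the electron-rich benzylic silyl ether or cleave the benzyl ether flanked by two methoxy groups. The congested enolate may also react slowly with the formaldehyde equivalent. The fallback avoids Lewis acids and sets C2 by enamine catalysis:
- From 12, LiBH4 would give the 3,3-diarylpropan-1-ol F9, with 6 recovered.
- Dess–Martin oxidation would give the aldehyde F10.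
- α-Hydroxymethylation with aqueous formaldehyde and a diarylprolinol silyl ether catalyst of the antipode that gives 2S (buffered toluene, rt) would give the β-hydroxy aldehyde F11.
- Immediate silylation with TBDPSCl/imidazole rejoins the route at 17.

**Step 14.** The reagent may also attack the primary tert-butyldiphenylsilyl ether, or the labile para-alkoxybenzyl bromide may decompose during the reaction. The fallback separates unmasking from activation:
- From 18, PPTS in MeOH at rt would release the benzylic alcohol F12 selectively.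
- An Appel reaction (CBr4, PPh3, CH2Cl2, 0 °C) then gives 19, to be used directly in step 15.

**Step 6.** Oxidative addition to the electron-rich, doubly ortho-substituted bromide may be slow, and 7 may polymerize on prolonged heating. The fallback replaces the Heck reaction by an olefination:
- From 5, bromine–lithium exchange (n-BuLi, THF, −78 °C) and formylation with DMF would give the aldehyde F13.
- The phosphonate F14 would be made from 6 and 2-(diethoxyphosphoryl)acetyl chloride.
- A Horner–Wadsworth–Emmons reaction of F13 with F14 under Masamune–Roush conditions (LiCl, i-Pr2NEt, MeCN) would give the E-enoyl imide 8.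

## Further compounds

F1 | step 15 | (Z)-vinyl iodide from 17 (C1 and C2 as in 17) | COc1cc([C@@H](c2c(CO[Si](C)(C)C(C)(C)C)cc(OC)c(OCc3ccccc3)c2OC)[C@@H](CO[Si](c2ccccc2)(c2ccccc2)C(C)(C)C)/C=C\I)cc(OC)c1OCc1ccccc1
F2 | step 15 | (Z)-alkenyl pinacolboronate, geometric isomer of 18 | COc1cc([C@@H](c2c(CO[Si](C)(C)C(C)(C)C)cc(OC)c(OCc3ccccc3)c2OC)[C@@H](CO[Si](c2ccccc2)(c2ccccc2)C(C)(C)C)/C=C\B2OC(C)(C)C(C)(C)O2)cc(OC)c1OCc1ccccc1
F3 | step 15 | (Z)-configured benzylic bromide, geometric isomer of 19 | COc1cc([C@@H](c2c(CBr)cc(OC)c(OCc3ccccc3)c2OC)[C@@H](CO[Si](c2ccccc2)(c2ccccc2)C(C)(C)C)/C=C\B2OC(C)(C)C(C)(C)O2)cc(OC)c1OCc1ccccc1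
F4 | step 8 | methyl (E)-3-{3-(benzyloxy)-6-[(tert-butyldimethylsilyloxy)methyl]-2,4-dimethoxyphenyl}prop-2-enoate | COC(=O)/C=C/c1c(CO[Si](C)(C)C(C)(C)C)cc(OC)c(OCc2ccccc2)c1OC
F5 | step 8 | [4-(benzyloxy)-3,5-dimethoxyphenyl]boronic acid | COc1cc(B(O)O)cc(OC)c1OCc1ccccc1
F6 | step 8 | methyl (3S)-3-[4-(benzyloxy)-3,5-dimethoxyphenyl]-3-{3-(benzyloxy)-6-[(tert-butyldimethylsilyloxy)methyl]-2,4-dimethoxyphenyl}propanoate | COc1cc([C@@H](c2c(CO[Si](C)(C)C(C)(C)C)cc(OC)c(OCc3ccccc3)c2OC)CC(=O)OC)cc(OC)c1OCc1ccccc1
F7 | step 8 | (3S)-3-[4-(benzyloxy)-3,5-dimethoxyphenyl]-3-{3-(benzyloxy)-6-[(tert-butyldimethylsilyloxy)methyl]-2,4-dimethoxyphenyl}propanoic acid | COc1cc([C@@H](c2c(CO[Si](C)(C)C(C)(C)C)cc(OC)c(OCc3ccccc3)c2OC)CC(=O)O)cc(OC)c1OCc1ccccc1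
F8 | step 8 | mixed pivalic anhydride of acid F7 | COc1cc([C@@H](c2c(CO[Si](C)(C)C(C)(C)C)cc(OC)c(OCc3ccccc3)c2OC)CC(=O)OC(=O)C(C)(C)C)cc(OC)c1OCc1ccccc1
F9 | step 9 | (3S)-3-[4-(benzyloxy)-3,5-dimethoxyphenyl]-3-{3-(benzyloxy)-6-[(tert-butyldimethylsilyloxy)methyl]-2,4-dimethoxyphenyl}propan-1-ol | COc1cc([C@@H](c2c(CO[Si](C)(C)C(C)(C)C)cc(OC)c(OCc3ccccc3)c2OC)CCO)cc(OC)c1OCc1ccccc1
F10 | step 9 | (3S)-3-[4-(benzyloxy)-3,5-dimethoxyphenyl]-3-{3-(benzyloxy)-6-[(tert-butyldimethylsilyloxy)methyl]-2,4-dimethoxyphenyl}propanal | COc1cc([C@@H](c2c(CO[Si](C)(C)C(C)(C)C)cc(OC)c(OCc3ccccc3)c2OC)CC=O)cc(OC)c1OCc1ccccc1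
F11 | step 9 | (2S,3S)-3-[4-(benzyloxy)-3,5-dimethoxyphenyl]-3-{3-(benzyloxy)-6-[(tert-butyldimethylsilyloxy)methyl]-2,4-dimethoxyphenyl}-2-(hydroxymethyl)propanal | COc1cc([C@@H](c2c(CO[Si](C)(C)C(C)(C)C)cc(OC)c(OCc3ccccc3)c2OC)[C@@H](CO)C=O)cc(OC)c1OCc1ccccc1
F12 | step 14 | benzylic alcohol corresponding to 18 (tert-butyldimethylsilyl group removed; alkenylboronate and tert-butyldiphenylsilyl ether retained) | COc1cc([C@@H](c2c(CO)cc(OC)c(OCc3ccccc3)c2OC)[C@@H](CO[Si](c2ccccc2)(c2ccccc2)C(C)(C)C)/C=C/B2OC(C)(C)C(C)(C)O2)cc(OC)c1OCc1ccccc1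
F13 | step 6 | 3-(benzyloxy)-6-[(tert-butyldimethylsilyloxy)methyl]-2,4-dimethoxybenzaldehyde | COc1cc(CO[Si](C)(C)C(C)(C)C)c(C=O)c(OC)c1OCc1ccccc1
F14 | step 6 | (R)-4-benzyl-3-[2-(diethoxyphosphoryl)acetyl]oxazolidin-2-one | CCOP(=O)(CC(=O)N1[C@H](Cc2ccccc2)COC1=O)OCC
A1 | alternative 1 | 4-benzyl-3-[(E)-3-(4-hydroxy-3,5-dimethoxyphenyl)prop-2-enoyl]oxazolidin-2-one (one enantiomer; the SMILES of A1 and A2 omit the configuration of the auxiliary) | COc1cc(/C=C/C(=O)N2C(Cc3ccccc3)COC2=O)cc(OC)c1O
A2 | alternative 1 | trans-1-aryl-1,2-dihydronaphthalene-2,3-dicarbonyl bis(oxazolidinone) with both phenols free | COc1cc([C@H]2c3c(cc(OC)c(O)c3OC)C=C(C(=O)N3C(Cc4ccccc4)COC3=O)[C@@H]2C(=O)N2C(Cc3ccccc3)COC2=O)cc(OC)c1O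
A3 | alternative 2 | 7-(benzyloxy)-1-[4-(benzyloxy)-3,5-dimethoxyphenyl]-6,8-dimethoxy-1,4-dihydronaphthalene (C1 configured as in the target) | COc1cc([C@H]2c3c(cc(OC)c(OCc4ccccc4)c3OC)CC=C2)cc(OC)c1OCc1ccccc1
A4 | alternative 2 | dichloroketene | ClC(Cl)=C=O
A5 | alternative 2 | cis-fused 2,2-dichlorocyclobutanone on C2–C3 of the 1-aryltetralin | COc1cc([C@H]2c3c(cc(OC)c(OCc4ccccc4)c3OC)C[C@@H]5C(=O)C(Cl)(Cl)[C@H]25)cc(OC)c1OCc1ccccc1
A6 | alternative 3 | 4-(benzyloxy)-2-[4-(benzyloxy)-3,5-dimethoxybenzyl]-3,5-dimethoxybenzaldehyde | COc1cc(Cc2c(C=O)cc(OC)c(OCc3ccccc3)c2OC)cc(OC)c1OCc1ccccc1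
A7 | alternative 3 | dimethyl fumarate | COC(=O)/C=C/C(=O)OC
A8 | alternative 3 | dimethyl 1-aryl-4-hydroxytetralin-2,3-dicarboxylate (1,2-trans, 2,3-trans, 3,4-cis) | COc1cc([C@H]2c3c(cc(OC)c(OCc4ccccc4)c3OC)[C@@H](O)[C@@H](C(=O)OC)[C@@H]2C(=O)OC)cc(OC)c1OCc1ccccc1
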